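Per second of bath time I counted what each molecule did, and I left this note for whoever took over the three flasks.

| setting | winter | dawn | summer |
|---|---|---|---|
| left-handed substrate | 0.10 M | 0.10 M | 0.10 M |
| gas | 17 mM (held) | 17 mM (held) | 17 mM (held) |
| right-handed substrate | 0.10 M | 0.10 M | 0.10 M |
| temperature | 90 °C | 70 °C | 50 °C |
| time | 6.0 min | 6.0 min | 6.0 min |

    right-handed substrate ⇌ achiral form (K3 = 0.72, k3 = 0.0019 /s, Ea3 = 91.0 kJ/mol, ΔH3 = −5.00 kJ/mol)
    2 reagent → self-condensation product (k2 = 0.071 /M/s, Ea2 = 65.0 kJ/mol)
    left-handed substrate ⇌ achiral form (K3 = 0.72, k3 = 0.0019 /s, Ea3 = 91.0 kJ/mol, ΔH3 = −5.00 kJ/mol)
    reagent + right-handed substrate → right-handed product (k4 = 0.43 /M/s, Ea4 = 54.0 kJ/mol)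
    reagent + left-handed substrate → left-handed product (k5 = 1.2 /M/s, Ea5 = 37.0 kJ/mol)
    gas ⇌ reagent, rate k6*(csat - [reagent]) (k6 = 0.0079 /s, csat = 17 mM)
    (constants at 50 °C)

- reagent is single-handed; left-handed substrate and right-handed substrate are mirror images of each other, charged as a racemate, each of them at the stated concentration
- where a step has two of a species, its rate is k times that concentration squared, and two are used at each turn
- at the start none of reagent is dissolved
- at 50 °C the constants are as listed, elsewhere as the activation energies and enthalpies make them
- the handed part of reagent does not stay in what it makes, so the products of the two hands are mirror images too

- which flask leads in share of left-handed product in all that became left-handed product or right-handed product ("all alike" within 1.5 percentage points) (winter / dawn / summer / all alike)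
- share of left-handed product in all that became left-handed product or right-handed product, winter
- share of left-handed product in all that became left-handed product or right-handed product, dawn
- share of left-handed product in all that became left-handed product or right-handed product, summer

When you came, the flasks held substrate of both hands, its achiral form, and reagent passing through at a low level. The gas could deliver at most 0.0483 M of reagent in 6.0 min, a quarter of the substrate charged, so I took reagent as the limiting reagent. Each capture step is first order in reagent, so the reagent level cancels when the two are compared.

At 50 °C the two capture constants split 73.6% to 26.4%. I call the left part the handed share S: the constant of reagent with left-handed substrate over the sum of that constant and the right-handed one, both at the bath temperature, which is the product share while the substrates stand equal. It gave 65.9% at dawn and 58.2% in winter. Keep each bath at its set temperature, because S differed between them, standing higher in summer than in winter.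

Then I counted turnovers, n, the constant from substrate to achiral form times the time: 28.5 in winter, 0.684 in summer. With n far above one in winter I expected level hands there and committed to S. With n below one in summer I expected summer's left-handed substrate to thin, which put summer under S.

The forecast gave 58%, 65.1% and 71%, with summer leading, holding that “racemisation through the achiral form almost erases the depletion of the left-handed substrate at 70–90 °C and only trims the share by a couple of points at 50 °C”. Its dawn figure stood under my S.

The flasks gave 58.1% in winter, 65.1% at dawn and 71.3% in summer, so summer led. Summer stood 2.3 percentage points under S, with 51% of its left-handed substrate left against 64% of the right-handed. For the neighbour at 75 °C, S gave 63.9% and the flask read 63.4%. The winter flask had not come to rest at 6.0 min, holding 29.4% left-handed substrate. By 60.0 min that had fallen to 0%, and winter's share stayed at 57.9%, while dawn went to 63.4% and summer to 61.1%.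

The constants used here belong to no real substance; what happens was integrated by code.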